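The dihydropyranone ring is cut into a three-atom unit O1–C2–C3 and a three-atom unit C4–C5–C6, exploiting the 1,3-relationship between the ring oxygen O1 and the C4 ketone and the vinylogous-ester polarity of C5=C6. In one operation a dilithiated β-oxido carbanion, made by reductive opening of (S)-propylene oxide, C-acylates an alkynyl Weinreb amide (C3–C4), and the acid quench closes the ring by 6-endo attack of the carbinol oxygen on the ynone β-carbon (O1–C6). The precursor is an acyclic, silyl-protected ynamide from methyl (R)-3-hydroxy-2-methylpropanoate. The resulting pyranone alcohol becomes an alkylzinc reagent that is joined last to the chromone C-6 position of 6-iodoeugenin by Negishi coupling.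

Key step: step 5

Assumption: noreugenin, methyl (R)-3-hydroxy-2-methylpropanoate and (S)-propylene oxide are taken as commercial; the target is read as (2S) in the pyranone ring and (R) at the side-chain CH(CH3), and the primary silyl ether is deliberately allowed to fall in the acid quench of step 5.

**Step 1**
Reactants: 1 methyl (R)-3-hydroxy-2-methylpropanoate
Product: 2 methyl (R)-3-[(tert-butyldimethylsilyl)oxy]-2-methylpropanoate
Conditions: TBSCl, imidazole, CH2Cl2, 0 → 23 °C
Reagents that add atoms: tert-butyldimethylsilyl chloride, CC(C)(C)[Si](C)(C)Cl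
Why: Standard imidazole-promoted silylation of a primary alcohol; the α-stereocenter is not touched.

**Step 2**
Reactants: 2 methyl (R)-3-[(tert-butyldimethylsilyl)oxy]-2-methylpropanoate
Product: 3 (R)-3-[(tert-butyldimethylsilyl)oxy]-2-methylpropanal
Conditions: i-Bu2AlH (1.1 equiv), CH2Cl2, −78 °C; MeOH, then aq. potassium sodium tartrate; used crude
Reagents that add atoms: none
Why: Partial ester reduction by i-Bu2AlH at −78 °C should stop at the aldehyde because the aluminium hemiacetal survives until the cold quench, and the non-basic work-up protects the α-stereocenter.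

**Step 3**
Reactants: 3 (R)-3-[(tert-butyldimethylsilyl)oxy]-2-methylpropanal
Product: 4 (S)-tert-butyl[(4,4-dibromo-2-methylbut-3-en-1-yl)oxy]dimethylsilane
Conditions: CBr4, PPh3, CH2Cl2, 0 °C
Reagents that add atoms: carbon tetrabromide, BrC(Br)(Br)Br
Why: Corey–Fuchs dibromoolefination (Wittig reaction with Ph3P=CBr2) runs under neutral conditions, so the α-stereocenter should be retained.

**Step 4**
Reactants: 4 (S)-tert-butyl[(4,4-dibromo-2-methylbut-3-en-1-yl)oxy]dimethylsilane
Product: 6 (S)-5-[(tert-butyldimethylsilyl)oxy]-N-methoxy-N,4-dimethylpent-2-ynamide, via lithium acetylide 5 (not isolated)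
Conditions: n-BuLi (2.1 equiv), THF, −78 → 0 °C; then ClC(O)N(OMe)Me, −78 → 23 °C
Reagents that add atoms: N-methoxy-N-methylcarbamoyl chloride, CON(C)C(Cl)=O
Why: The second stage of the Corey–Fuchs reaction (Br/Li exchange, α-elimination with Fritsch–Buttenberg–Wiechell 1,2-shift, deprotonation) gives the acetylide, and its C-acylation by the carbamoyl chloride is a standard entry to alkynyl Weinreb amides that leaves the propargylic stereocenter alone.

**Step 5**
Reactants: 6 (S)-5-[(tert-butyldimethylsilyl)oxy]-N-methoxy-N,4-dimethylpent-2-ynamide; 7 (S)-propylene oxide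
Product: 11 (2S)-6-[(2R)-1-hydroxypropan-2-yl]-2-methyl-2,3-dihydro-4H-pyran-4-one, via dilithio β-oxido carbanion 8 (not isolated), via tetrahedral dilithium adduct 9 (not isolated), via β-hydroxy ynone 10 (not isolated)
Conditions: 7, lithium 4,4′-di-tert-butylbiphenylide (2 equiv per 7, none in excess), THF, −78 °C; then 6, −78 → −40 °C; then TsOH·H2O (excess), MeOH, −78 → 23 °C
Reagents that add atoms: none
Why: Two-electron reductive cleavage of the less substituted C–O bond of 7 gives the C3-lithio, O1-lithium alkoxide 8 with C2 untouched, and its carbanion adds 1,2 to the Weinreb ynamide 6 (bond C3–C4) to give the chelated adduct 9, which blocks over-addition and keeps the ynone masked until the quench. Acidification releases β-hydroxy ynone 10, whose hydroxyl O1 adds to the polarized β-carbon C6 in a 6-endo-dig oxa-Michael closure (directly or through the methanol adduct) to the vinylogous ester, while TsOH in MeOH also removes the primary silyl ether. The closest known reaction types are reductive lithiation of epoxides to β-lithioalkoxides, the Weinreb ketone synthesis of ynones and the acid-mediated cyclization of β-hydroxy ynones to 2,3-dihydro-4H-pyran-4-ones, here run in one flask. No new stereocenter is formed: C2 (S) is carried from 7 and the side-chain center from 1. The step needs opening to the primary carbanion (secured by the preference for the more substituted alkoxide), 1,2-addition faster than propargylic deprotonation or conjugate addition (secured by −78 °C and the amide chelate) and 6-endo over 5-exo closure (secured by ynone polarization under Brønsted acid without a π-acidic metal). Because the ynone is only set free under acid, the propargylic center never meets base as a ketone and should not epimerize.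

**Step 6**
Reactants: 11 (2S)-6-[(2R)-1-hydroxypropan-2-yl]-2-methyl-2,3-dihydro-4H-pyran-4-one
Product: 12 (2S)-6-[(2S)-1-iodopropan-2-yl]-2-methyl-2,3-dihydro-4H-pyran-4-one
Conditions: PPh3, I2, imidazole, CH2Cl2, 0 °C
Reagents that add atoms: iodine, II
Why: Appel-type iodination of an unhindered primary alcohol under near-neutral conditions that a vinylogous ester tolerates; the neighbouring stereocenter is not involved and changes descriptor to S only through the priority rules.

**Step 7**
Reactants: 13 noreugenin (5,7-dihydroxy-2-methyl-4H-chromen-4-one)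
Product: 14 eugenin (5-hydroxy-7-methoxy-2-methyl-4H-chromen-4-one)
Conditions: MeI (1.1 equiv), K2CO3, acetone, reflux
Reagents that add atoms: iodomethane, CI
Why: Williamson methylation is selective for the more acidic, non-chelated 7-OH because the 5-OH is locked in a hydrogen bond to the C4 carbonyl.

**Step 8**
Reactants: 14 eugenin
Product: 15 6-iodoeugenin (5-hydroxy-6-iodo-7-methoxy-2-methyl-4H-chromen-4-one)
Conditions: BnMe3N+ ICl2− (1.05 equiv), CaCO3, CH2Cl2/MeOH, 23 °C
Reagents that add atoms: benzyltrimethylammonium dichloroiodate, C[N+](C)(C)Cc1ccccc1.Cl[I-]Cl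
Why: Electrophilic aromatic iodination with a mild iodonium source; in 5-hydroxy-7-alkoxy chromones and flavones the hydrogen-bonded 5-OH steers substitution to its free ortho position C6 (the 5-O-alkyl series reacts at C8), and CaCO3 takes up the HCl.

**Step 9**
Reactants: 12 (2S)-6-[(2S)-1-iodopropan-2-yl]-2-methyl-2,3-dihydro-4H-pyran-4-one; 15 6-iodoeugenin
Product: 17 5-hydroxy-7-methoxy-2-methyl-6-{(2R)-2-[(2S)-2-methyl-4-oxo-3,4-dihydro-2H-pyran-6-yl]propyl}-4H-chromen-4-one, via alkylzinc iodide 16 (not isolated)
Conditions: 12, Zn dust (activated with BrCH2CH2Br/TMSCl), LiCl, THF, 40 °C; then slow addition to 15, Pd(OAc)2 (cat.), SPhos (2-dicyclohexylphosphino-2′,6′-dimethoxybiphenyl), THF, 25 → 50 °C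
Reagents that add atoms: none
Why: Negishi sp3–sp2 cross-coupling: zinc inserts into the primary C–I bond without touching the vinylogous ester, and palladium with a bulky electron-rich biarylphosphine should couple the alkylzinc iodide with the di-ortho-substituted aryl iodide faster than β-hydride elimination or protonolysis by the hydrogen-bonded phenol; no stereocenter is formed or touched.

**Compound list**

1 | methyl (R)-3-hydroxy-2-methylpropanoate | OC[C@@H](C)C(=O)OC | starting material
2 | methyl (R)-3-[(tert-butyldimethylsilyl)oxy]-2-methylpropanoate | CC(C)(C)[Si](C)(C)OC[C@@H](C)C(=O)OC | intermediate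
3 | (R)-3-[(tert-butyldimethylsilyl)oxy]-2-methylpropanal | CC(C)(C)[Si](C)(C)OC[C@@H](C)C=O | intermediate
4 | (S)-tert-butyl[(4,4-dibromo-2-methylbut-3-en-1-yl)oxy]dimethylsilane | CC(C)(C)[Si](C)(C)OC[C@@H](C)C=C(Br)Br | intermediate
5 | lithium (S)-4-[(tert-butyldimethylsilyl)oxy]-3-methylbut-1-yn-1-ide (lithium acetylide, not isolated) | CC(C)(C)[Si](C)(C)OC[C@@H](C)C#C[Li] | intermediate
6 | (S)-5-[(tert-butyldimethylsilyl)oxy]-N-methoxy-N,4-dimethylpent-2-ynamide | CC(C)(C)[Si](C)(C)OC[C@@H](C)C#CC(=O)N(C)OC | intermediate
7 | (S)-propylene oxide ((S)-2-methyloxirane) | C[C@H]1CO1 | starting material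
8 | dilithium (S)-1-lithiopropan-2-olate (dilithio β-oxido carbanion, not isolated) | [Li]C[C@H](C)O[Li] | intermediate
9 | dilithium (2S,7S)-8-[(tert-butyldimethylsilyl)oxy]-4-[methoxy(methyl)amino]-7-methyloct-5-yne-2,4-diolate (tetrahedral adduct, both C4 epimers, not isolated) | CC(C)(C)[Si](C)(C)OC[C@@H](C)C#CC(O[Li])(C[C@H](C)O[Li])N(C)OC | intermediate
10 | (2S,7S)-8-[(tert-butyldimethylsilyl)oxy]-2-hydroxy-7-methyloct-5-yn-4-one (β-hydroxy ynone, not isolated) | CC(C)(C)[Si](C)(C)OC[C@@H](C)C#CC(=O)C[C@H](C)O | intermediate
11 | (2S)-6-[(2R)-1-hydroxypropan-2-yl]-2-methyl-2,3-dihydro-4H-pyran-4-one | OC[C@@H](C)C1=CC(=O)C[C@H](C)O1 | intermediate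
12 | (2S)-6-[(2S)-1-iodopropan-2-yl]-2-methyl-2,3-dihydro-4H-pyran-4-one | IC[C@@H](C)C1=CC(=O)C[C@H](C)O1 | intermediate
13 | noreugenin (5,7-dihydroxy-2-methyl-4H-chromen-4-one) | Cc1cc(=O)c2c(O)cc(O)cc2o1 | starting material
14 | eugenin (5-hydroxy-7-methoxy-2-methyl-4H-chromen-4-one) | COc1cc2oc(C)cc(=O)c2c(O)c1 | intermediate
15 | 6-iodoeugenin (5-hydroxy-6-iodo-7-methoxy-2-methyl-4H-chromen-4-one) | COc1cc2oc(C)cc(=O)c2c(O)c1I | intermediate
16 | iodo{(2S)-2-[(2S)-2-methyl-4-oxo-3,4-dihydro-2H-pyran-6-yl]propyl}zinc (alkylzinc iodide, not isolated) | I[Zn]C[C@@H](C)C1=CC(=O)C[C@H](C)O1 | intermediate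
17 | 5-hydroxy-7-methoxy-2-methyl-6-{(2R)-2-[(2S)-2-methyl-4-oxo-3,4-dihydro-2H-pyran-6-yl]propyl}-4H-chromen-4-one | COc1cc2oc(C)cc(=O)c2c(O)c1C[C@@H](C)C1=CC(=O)C[C@H](C)O1 | target

Total step count: 9. Longest linear sequence: 7 steps (steps 1–6 and 9); steps 7 and 8 form the second branch.

**Steps most likely to fail**

Step 5. The dianion 8 may lose lithium oxide by β-elimination to propene before it is trapped. It may also act as a base at the propargylic C–H of 6, or add in conjugate fashion instead of at the amide carbonyl. Ring closure after the quench may stall at open methanol adducts. The fallback forms the C4–C5 bond instead and sets out from dibromoolefin 4, which n-BuLi converts as in step 4 into lithium acetylide 5. Separately, commercial ethyl (S)-3-hydroxybutanoate is treated with MeNHOMe·HCl and i-PrMgCl in THF at −20 °C to give (S)-3-hydroxy-N-methoxy-N-methylbutanamide F1. One further equivalent of i-PrMgCl turns this in the flask into its chloromagnesium alkoxide F2, to which 5 is added at −78 → 0 °C. Aqueous NH4Cl work-up then gives the β-hydroxy ynone 10, now isolated. Here the fallback comes back to the route: TsOH·H2O in MeOH at 23 °C cyclizes and desilylates 10 to 11 as in the second half of step 5.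

Step 9. The alkylzinc may be protonated by the phenol, and palladium may be held by the peri-hydroxy-ketone chelate. Oxidative addition at the doubly ortho-substituted iodide may be slow, leaving time for β-hydride elimination from the alkylpalladium toward the conjugated isopropenyl dienone. The fallback removes the acidic, chelating group before the coupling and sets out from 15. Ac2O, pyridine and catalytic DMAP in CH2Cl2 should give 6-iodo-7-methoxy-2-methyl-4-oxo-4H-chromen-5-yl acetate F3. This is coupled with 16 (from 12, as in step 9) under Pd(OAc)2/SPhos to the 5-O-acetyl derivative of the target F4. Brief treatment with K2CO3 in MeOH at 0 °C cleaves the activated peri-acetate and comes back to the route at 17.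

Step 4. Acylation of acetylide 5 by the sluggish carbamoyl chloride may be incomplete, residual n-BuLi may attack the reagent, and a second acetylide may add to the product ynamide. The fallback replaces carbamoylation by carboxylation and amide coupling and sets out from 4. n-BuLi (2.1 equiv) in THF at −78 °C gives 5, which is quenched with CO2 gas and acidified to (S)-5-[(tert-butyldimethylsilyl)oxy]-4-methylpent-2-ynoic acid F5. Coupling with MeNHOMe·HCl, EDC·HCl and N-methylmorpholine in CH2Cl2 at 0 °C then comes back to the route at 6.

**Further compounds**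

F1 | step 5 | (S)-3-hydroxy-N-methoxy-N-methylbutanamide | C[C@H](O)CC(=O)N(C)OC
F2 | step 5 | chloromagnesium (S)-4-[methoxy(methyl)amino]-4-oxobutan-2-olate | C[C@H](O[Mg]Cl)CC(=O)N(C)OC
F3 | step 9 | 6-iodo-7-methoxy-2-methyl-4-oxo-4H-chromen-5-yl acetate | COc1cc2oc(C)cc(=O)c2c(OC(C)=O)c1I
F4 | step 9 | 7-methoxy-2-methyl-6-{(2R)-2-[(2S)-2-methyl-4-oxo-3,4-dihydro-2H-pyran-6-yl]propyl}-4-oxo-4H-chromen-5-yl acetate | COc1cc2oc(C)cc(=O)c2c(OC(C)=O)c1C[C@@H](C)C1=CC(=O)C[C@H](C)O1
F5 | step 4 | (S)-5-[(tert-butyldimethylsilyl)oxy]-4-methylpent-2-ynoic acid | CC(C)(C)[Si](C)(C)OC[C@@H](C)C#CC(O)=O
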